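**Retrosynthetic overview**

- The last step frees the three phenols of 6-[(6,7-dimethoxycoumarin-5-yl)oxy]-7-methoxycoumarin. Unit A (the 6-aryloxy-7-hydroxycoumarin) is bought whole as isoscopoletin; only its C6–O bond to ring B is made, by substitution on a squarate-derived vinylogous acid chloride.
- Ring C (the lactone ring of the second coumarin) is cut at O1–C2 and C3=C4: a C4a propanal chain and the C8a phenol give the lactol, then the dihydrocoumarin, then the coumarin.
- Ring B (the benzene ring of the second coumarin) carries the meta pair C7–OH and C8a–O with C8–H between them. This is the feature the strategy rests on: ring B is cut at C7–C8, C8a–C4a and C6–C7 into a two-carbon oxyalkyne (C8, C8a) and a cyclobutenone carrying C7 (carbonyl), C4a (chain), C5 (aryloxy) and C6 (methoxy).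
- The cyclobutenone comes from dimethyl squarate by Grignard addition–rearrangement, OMe → Cl → OAr exchange, regioselective hydride reduction and O-methylation.
- Order of ring formation: unit A is bought, ring B is closed by the benzannulation, ring C is closed last.

Key step: step 9

Remark: the target is achiral; every chiral intermediate is formed as a racemate and its stereocentre is erased later. In the transient ketenes the methoxy group is assumed to rotate outward on ring opening.

**Route**

Step 1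
Reactants: 1 dimethyl squarate; 2 2-(2-bromoethyl)-1,3-dioxolane
Product: 6 3-[2-(1,3-dioxolan-2-yl)ethyl]-4-methoxycyclobut-3-ene-1,2-dione, via Grignard reagent 3 (not isolated), via magnesium alkoxide 4 (not isolated), via trifluoroacetate 5 (not isolated)
Conditions: Mg, THF, 25 °C; 1, THF, −78 °C; (CF3CO)2O, −78 °C; then aq NaHCO3, 0 °C
Reagents that add atoms: water, O
Why: 1,2-addition of the Grignard reagent to one squarate carbonyl and trifluoroacetylation of the alkoxide give an allylic ester that ionises with help of the neighbouring methoxy group and is hydrolysed on the buffered work-up to the 3-alkyl-4-methoxycyclobutenedione (squarate addition–rearrangement), which should leave the dioxolane intact.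

Step 2
Reactants: 6 3-[2-(1,3-dioxolan-2-yl)ethyl]-4-methoxycyclobut-3-ene-1,2-dione
Product: 7 sodium 2-[2-(1,3-dioxolan-2-yl)ethyl]-3,4-dioxocyclobut-1-en-1-olate
Conditions: NaI, acetone, 50 °C
Reagents that add atoms: sodium iodide, [Na+].[I-]
Why: the vinylogous methyl ester of a strongly acidic alkylsquaric acid is a good methyl donor, so SN2 O-demethylation by iodide should give the salt under neutral, water-free conditions that spare the acetal.

Step 3
Reactants: 7 sodium 2-[2-(1,3-dioxolan-2-yl)ethyl]-3,4-dioxocyclobut-1-en-1-olate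
Product: 8 3-chloro-4-[2-(1,3-dioxolan-2-yl)ethyl]cyclobut-3-ene-1,2-dione
Conditions: (COCl)2, DMF (cat.), CH2Cl2, 0 °C to rt
Reagents that add atoms: oxalyl chloride, O=C(Cl)C(=O)Cl
Why: Vilsmeier-type activation of the vinylogous carboxylate followed by chloride addition–elimination should give the vinylogous acid chloride without free acid, as in the preparation of squaric acid chlorides.

Step 4
Reactants: 8 3-chloro-4-[2-(1,3-dioxolan-2-yl)ethyl]cyclobut-3-ene-1,2-dione; 9 6-hydroxy-7-methoxycoumarin (isoscopoletin)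
Product: 10 3-[2-(1,3-dioxolan-2-yl)ethyl]-4-[(7-methoxy-2-oxo-2H-chromen-6-yl)oxy]cyclobut-3-ene-1,2-dione
Conditions: iPr2NEt, CH2Cl2, −20 to 0 °C
Reagents that add atoms: none
Why: addition–elimination of the phenoxide at the chlorine-bearing carbon (vinylogous acylation of a phenol) should form the C5–O aryl ether bond, the hindered amine serving only as base.

Step 5
Reactants: 10 3-[2-(1,3-dioxolan-2-yl)ethyl]-4-[(7-methoxy-2-oxo-2H-chromen-6-yl)oxy]cyclobut-3-ene-1,2-dione
Product: 11 2-[2-(1,3-dioxolan-2-yl)ethyl]-4-hydroxy-3-[(7-methoxy-2-oxo-2H-chromen-6-yl)oxy]cyclobut-2-en-1-one (racemic)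
Conditions: LiAlH(OtBu)3, THF, −78 °C; then pH 7 buffer
Reagents that add atoms: none
Why: regioselective 1,2-hydride reduction, since the carbonyl next to the aryloxy carbon is a cross-conjugated ketone and more electrophilic than the vinylogous ester carbonyl, and the bulky hydride should not touch the coumarin lactone at −78 °C; the new carbinol centre is racemic and is lost in step 9.

Step 6
Reactants: 11 2-[2-(1,3-dioxolan-2-yl)ethyl]-4-hydroxy-3-[(7-methoxy-2-oxo-2H-chromen-6-yl)oxy]cyclobut-2-en-1-one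
Product: 12 2-[2-(1,3-dioxolan-2-yl)ethyl]-4-methoxy-3-[(7-methoxy-2-oxo-2H-chromen-6-yl)oxy]cyclobut-2-en-1-one (racemic)
Conditions: MeI, Ag2O, 4 Å MS, MeCN, rt, dark
Reagents that add atoms: iodomethane, CI
Why: Purdie methylation of the secondary alcohol runs under near-neutral conditions, so the aryl vinylogous ester and the strained enone should survive.

Step 7
Reactants: 13 ethynyltrimethylsilane
Product: 16 triisopropyl{[(trimethylsilyl)ethynyl]oxy}silane, via lithium acetylide 14 (not isolated), via lithium ynolate 15 (not isolated)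
Conditions: n-BuLi, THF, −78 °C; LiOOtBu (from tBuOOH, LiN(SiMe3)2), −78 to 0 °C; TIPSOTf, −78 °C
Reagents that add atoms: tert-butyl hydroperoxide, CC(C)(C)OO; triisopropylsilyl trifluoromethanesulfonate, CC(C)[Si](OS(=O)(=O)C(F)(F)F)(C(C)C)C(C)C
Why: oxidation of a lithium acetylide by lithium tert-butyl peroxide gives the lithium ynolate, which the bulky, hard silyl triflate should silylate on oxygen to the silyl ynol ether.

Step 8
Reactants: 16 triisopropyl{[(trimethylsilyl)ethynyl]oxy}silane
Product: 17 (triisopropylsilyloxy)ethyne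
Conditions: K2CO3 (cat.), MeOH, 0 °C, short contact; pentane extraction
Reagents that add atoms: none
Why: base-catalysed methanolysis of the alkynyl–SiMe3 bond (protodesilylation) should be much faster than attack at the hindered O–Si(iPr)3 group.

Step 9
Reactants: 12 2-[2-(1,3-dioxolan-2-yl)ethyl]-4-methoxy-3-[(7-methoxy-2-oxo-2H-chromen-6-yl)oxy]cyclobut-2-en-1-one; 17 (triisopropylsilyloxy)ethyne
Product: 22 6-{6-[2-(1,3-dioxolan-2-yl)ethyl]-3-hydroxy-2-methoxy-5-[(triisopropylsilyl)oxy]phenoxy}-7-methoxy-2H-chromen-2-one, via vinylketene 18 (not isolated), via vinylcyclobutenone 19 (not isolated), via dienylketene 20 (not isolated), via cyclohexadienone 21 (not isolated)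
Conditions: 17 (3 equiv), toluene, 110 °C, sealed tube, argon
Reagents that add atoms: none
Why: Heat opens cyclobutenone 12 by a conrotatory four-electron process with the methoxy group turning outward, giving vinylketene 18; its ketene carbon (the future C7) is attacked by the nucleophilic CH terminus of the siloxyalkyne while the oxygen-bearing alkyne carbon bonds to C4a, a (2+2) addition across the ketene C=C bond that forms C7–C8 and C8a–C4a. The 4-vinylcyclobutenone 19 reopens to dienylketene 20, and benzene ring B is closed by a thermal six-electron disrotatory electrocyclisation forming C6–C7, after which dienone 21 tautomerises to the phenol. The closest known chemistry is the Danheiser benzannulation of cyclobutenones with trialkylsilyloxyalkynes, combined with the thermal ring opening of squarate-derived 4-alkoxycyclobutenones. No stereocentre remains, because the C6 centre of 21 is lost on aromatisation. The step needs the regiochemistry C7–C8 and C4a–C8a, which the polarisation of the ynol ether against the electrophilic ketene carbon secures, and it needs capture of 18 faster than its dimerisation, which the excess of alkyne and the neutral, nucleophile-free medium favour; the coumarin lactone, the aryl vinyl ether and the dioxolane should be spectators, and C7–OH and C8a–OSi emerge differentiated.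

Step 10
Reactants: 22 6-{6-[2-(1,3-dioxolan-2-yl)ethyl]-3-hydroxy-2-methoxy-5-[(triisopropylsilyl)oxy]phenoxy}-7-methoxy-2H-chromen-2-one
Product: 23 6-{6-[2-(1,3-dioxolan-2-yl)ethyl]-2,3-dimethoxy-5-[(triisopropylsilyl)oxy]phenoxy}-7-methoxy-2H-chromen-2-one
Conditions: MeI, K2CO3, acetone, 40 °C
Reagents that add atoms: iodomethane, CI
Why: Williamson methylation of the unhindered C7 phenol; the aryl silyl ether sits meta to the phenoxide, cannot migrate and should withstand dry carbonate.

Step 11
Reactants: 23 6-{6-[2-(1,3-dioxolan-2-yl)ethyl]-2,3-dimethoxy-5-[(triisopropylsilyl)oxy]phenoxy}-7-methoxy-2H-chromen-2-one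
Product: 25 6-[(2-hydroxy-6,7-dimethoxy-3,4-dihydro-2H-chromen-5-yl)oxy]-7-methoxy-2H-chromen-2-one (racemic lactol), via free phenol 24 (not isolated)
Conditions: TBAF, THF, 0 °C; then 2 M aq HCl, THF, rt
Reagents that add atoms: water, O
Why: fluoride cleaves the aryl silyl ether, and acid hydrolysis of the dioxolane then lets the C8a phenol close onto the aldehyde to the six-membered 2-chromanol (ring C); the anomeric centre forms as a mixture and is removed in step 12.

Step 12
Reactants: 25 6-[(2-hydroxy-6,7-dimethoxy-3,4-dihydro-2H-chromen-5-yl)oxy]-7-methoxy-2H-chromen-2-one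
Product: 26 6-[(6,7-dimethoxy-2-oxo-3,4-dihydro-2H-chromen-5-yl)oxy]-7-methoxy-2H-chromen-2-one
Conditions: nPr4N[RuO4] (cat.), NMO, 4 Å MS, CH2Cl2, rt
Reagents that add atoms: none
Why: Ley–Griffith oxidation of a lactol to the lactone is mild and should not attack the aryl ethers or the electron-rich ring.

Step 13
Reactants: 26 6-[(6,7-dimethoxy-2-oxo-3,4-dihydro-2H-chromen-5-yl)oxy]-7-methoxy-2H-chromen-2-one
Product: 27 6-[(6,7-dimethoxy-2-oxo-2H-chromen-5-yl)oxy]-7-methoxy-2H-chromen-2-one
Conditions: DDQ, 1,4-dioxane, 100 °C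
Reagents that add atoms: none
Why: DDQ dehydrogenation of a dihydrocoumarin; hydride abstraction from benzylic C4 is helped by the para C7 methoxy and the ortho oxygens, and loss of the C3 proton gives the coumarin.

Step 14
Reactants: 27 6-[(6,7-dimethoxy-2-oxo-2H-chromen-5-yl)oxy]-7-methoxy-2H-chromen-2-one
Product: 28 6,7-dihydroxy-5-[(7-hydroxy-2-oxo-2H-chromen-6-yl)oxy]-2H-chromen-2-one (CNP0197949.0)
Conditions: BBr3 (excess), CH2Cl2, −78 °C to rt; then H2O
Reagents that add atoms: none
Why: BBr3 cleaves all three aryl methyl ethers, while the diaryl ether and both coumarin lactones should be inert to it.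

**Compound list**

1 | dimethyl squarate | COC1=C(OC)C(=O)C1=O | starting material
2 | 2-(2-bromoethyl)-1,3-dioxolane | BrCCC1OCCO1 | starting material
3 | [2-(1,3-dioxolan-2-yl)ethyl]magnesium bromide | Br[Mg]CCC1OCCO1 | intermediate
4 | bromomagnesium alkoxide of 4-[2-(1,3-dioxolan-2-yl)ethyl]-4-hydroxy-2,3-dimethoxycyclobut-2-en-1-one | COC1=C(OC)C(O[Mg]Br)(CCC2OCCO2)C1=O | intermediate
5 | 1-[2-(1,3-dioxolan-2-yl)ethyl]-2,3-dimethoxy-4-oxocyclobut-2-en-1-yl trifluoroacetate | COC1=C(OC)C(OC(=O)C(F)(F)F)(CCC2OCCO2)C1=O | intermediate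
6 | 3-[2-(1,3-dioxolan-2-yl)ethyl]-4-methoxycyclobut-3-ene-1,2-dione | COC1=C(CCC2OCCO2)C(=O)C1=O | intermediate
7 | sodium 2-[2-(1,3-dioxolan-2-yl)ethyl]-3,4-dioxocyclobut-1-en-1-olate | [Na+].[O-]C1=C(CCC2OCCO2)C(=O)C1=O | intermediate
8 | 3-chloro-4-[2-(1,3-dioxolan-2-yl)ethyl]cyclobut-3-ene-1,2-dione | ClC1=C(CCC2OCCO2)C(=O)C1=O | intermediate
9 | 6-hydroxy-7-methoxycoumarin (isoscopoletin) | COc1cc2oc(=O)ccc2cc1O | starting material
10 | 3-[2-(1,3-dioxolan-2-yl)ethyl]-4-[(7-methoxy-2-oxo-2H-chromen-6-yl)oxy]cyclobut-3-ene-1,2-dione | O=C1C(=O)C(CCC2OCCO2)=C1Oc1cc2ccc(=O)oc2cc1OC | intermediate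
11 | 2-[2-(1,3-dioxolan-2-yl)ethyl]-4-hydroxy-3-[(7-methoxy-2-oxo-2H-chromen-6-yl)oxy]cyclobut-2-en-1-one (racemic) | OC1C(=O)C(CCC2OCCO2)=C1Oc1cc2ccc(=O)oc2cc1OC | intermediate
12 | 2-[2-(1,3-dioxolan-2-yl)ethyl]-4-methoxy-3-[(7-methoxy-2-oxo-2H-chromen-6-yl)oxy]cyclobut-2-en-1-one (racemic) | COC1C(=O)C(CCC2OCCO2)=C1Oc1cc2ccc(=O)oc2cc1OC | intermediate
13 | ethynyltrimethylsilane | C#C[Si](C)(C)C | starting material
14 | lithium (trimethylsilyl)acetylide | [Li]C#C[Si](C)(C)C | intermediate
15 | lithium 2-(trimethylsilyl)ethynolate | [Li+].[O-]C#C[Si](C)(C)C | intermediate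
16 | triisopropyl{[(trimethylsilyl)ethynyl]oxy}silane | C[Si](C)(C)C#CO[Si](C(C)C)(C(C)C)C(C)C | intermediate
17 | (triisopropylsilyloxy)ethyne | C#CO[Si](C(C)C)(C(C)C)C(C)C | intermediate
18 | vinylketene: 2-[2-(1,3-dioxolan-2-yl)ethyl]-4-methoxy-3-[(7-methoxy-2-oxo-2H-chromen-6-yl)oxy]buta-1,3-dien-1-one, methoxy cis to aryloxy | CO/C=C(\Oc1cc2ccc(=O)oc2cc1OC)C(CCC1OCCO1)=C=O | intermediate
19 | 4-[2-(1,3-dioxolan-2-yl)ethyl]-4-{2-methoxy-1-[(7-methoxy-2-oxo-2H-chromen-6-yl)oxy]ethenyl}-3-[(triisopropylsilyl)oxy]cyclobut-2-en-1-one (racemic) | O=C1C=C(O[Si](C(C)C)(C(C)C)C(C)C)C1(CCC2OCCO2)/C(Oc3cc4ccc(=O)oc4cc3OC)=C/OC | intermediate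
20 | dienylketene: 4-[2-(1,3-dioxolan-2-yl)ethyl]-6-methoxy-5-[(7-methoxy-2-oxo-2H-chromen-6-yl)oxy]-3-[(triisopropylsilyl)oxy]hexa-1,3,5-trien-1-one, ketenyl and vinyl groups cis | O=C=C/C(O[Si](C(C)C)(C(C)C)C(C)C)=C(CCC1OCCO1)\C(Oc1cc2ccc(=O)oc2cc1OC)=C\OC | intermediate
21 | 4-[2-(1,3-dioxolan-2-yl)ethyl]-6-methoxy-5-[(7-methoxy-2-oxo-2H-chromen-6-yl)oxy]-3-[(triisopropylsilyl)oxy]cyclohexa-2,4-dien-1-one (racemic) | COC1C(=O)C=C(O[Si](C(C)C)(C(C)C)C(C)C)C(CCC2OCCO2)=C1Oc1cc2ccc(=O)oc2cc1OC | intermediate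
22 | 6-{6-[2-(1,3-dioxolan-2-yl)ethyl]-3-hydroxy-2-methoxy-5-[(triisopropylsilyl)oxy]phenoxy}-7-methoxy-2H-chromen-2-one | COc1c(O)cc(O[Si](C(C)C)(C(C)C)C(C)C)c(CCC2OCCO2)c1Oc1cc2ccc(=O)oc2cc1OC | intermediate
23 | 6-{6-[2-(1,3-dioxolan-2-yl)ethyl]-2,3-dimethoxy-5-[(triisopropylsilyl)oxy]phenoxy}-7-methoxy-2H-chromen-2-one | COc1cc(O[Si](C(C)C)(C(C)C)C(C)C)c(CCC2OCCO2)c(Oc2cc3ccc(=O)oc3cc2OC)c1OC | intermediate
24 | 6-{2-[2-(1,3-dioxolan-2-yl)ethyl]-3-hydroxy-5,6-dimethoxyphenoxy}-7-methoxy-2H-chromen-2-one | COc1cc(O)c(CCC2OCCO2)c(Oc2cc3ccc(=O)oc3cc2OC)c1OC | intermediate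
25 | 6-[(2-hydroxy-6,7-dimethoxy-3,4-dihydro-2H-chromen-5-yl)oxy]-7-methoxy-2H-chromen-2-one (racemic lactol) | COc1cc2OC(O)CCc2c(Oc2cc3ccc(=O)oc3cc2OC)c1OC | intermediate
26 | 6-[(6,7-dimethoxy-2-oxo-3,4-dihydro-2H-chromen-5-yl)oxy]-7-methoxy-2H-chromen-2-one | COc1cc2OC(=O)CCc2c(Oc2cc3ccc(=O)oc3cc2OC)c1OC | intermediate
27 | 6-[(6,7-dimethoxy-2-oxo-2H-chromen-5-yl)oxy]-7-methoxy-2H-chromen-2-one | COc1cc2oc(=O)ccc2c(Oc2cc3ccc(=O)oc3cc2OC)c1OC | intermediate
28 | 6,7-dihydroxy-5-[(7-hydroxy-2-oxo-2H-chromen-6-yl)oxy]-2H-chromen-2-one (CNP0197949.0) | O=c1ccc2cc(Oc3c(O)c(O)cc4oc(=O)ccc34)c(O)cc2o1 | target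

**Summary**

Total step count: 14 (steps 1–6 main line, steps 7–8 alkyne branch, steps 9–14 after convergence).
Longest linear sequence: 12 steps (steps 1–6 and 9–14, from dimethyl squarate).

**Steps most likely to fail**

1. Step 9. The ring opening of 12 may need a temperature at which the vinylketene is consumed by dimerisation or by attack on its own aryloxy ring before the alkyne adds, and the siloxyalkyne may isomerise to the silylketene on long heating. The fallback is a Moore rearrangement that brings C7 and C8 in as a 1-methoxyvinyl group instead of an alkyne, and it sets out from 10. One equivalent of 1-methoxyvinyllithium (from methyl vinyl ether and t-BuLi, THF, −78 °C) should add to the ketone-like carbonyl next to the aryloxy carbon, and trapping the alkoxide with MeOTf would give 2-[2-(1,3-dioxolan-2-yl)ethyl]-4-methoxy-4-(1-methoxyethenyl)-3-[(7-methoxy-2-oxo-2H-chromen-6-yl)oxy]cyclobut-2-en-1-one F1. Heating F1 in toluene or xylene should open the ring with the methoxy group outward; the dienylketene closes onto the vinyl CH2 by six-electron electrocyclisation and tautomerises to the free phenol, with C6–OMe and C7–OMe already in place. This comes back to the route at 24, which is taken through the acid half of step 11 to 25.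

2. Step 5. Hydride may add to the aryloxy-bearing carbon and expel the phenoxide, both carbonyls may be reduced, or the hydroxycyclobutenone may lose the phenol on work-up. The fallback reduces before the aryl ether is installed and sets out from 6. LiAlH(OtBu)3 at −78 °C on this alkoxy dione should give 2-[2-(1,3-dioxolan-2-yl)ethyl]-4-hydroxy-3-methoxycyclobut-2-en-1-one F2, and Ag2O/MeI would give 2-[2-(1,3-dioxolan-2-yl)ethyl]-3,4-dimethoxycyclobut-2-en-1-one F3. Iodide demethylation of the vinylogous ester (NaI, 2-butanone, 60 °C) gives sodium 2-[2-(1,3-dioxolan-2-yl)ethyl]-4-methoxy-3-oxocyclobut-1-en-1-olate F4, whose two oxygen termini are equivalent, so oxalyl chloride with catalytic DMF gives a single 3-chloro-2-[2-(1,3-dioxolan-2-yl)ethyl]-4-methoxycyclobut-2-en-1-one F5. Substitution of the chloride by isoscopoletin 9 with iPr2NEt comes back to the route at 12.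

3. Step 8. Methanolysis at the O–Si bond may compete with cleavage of the C–Si bond, so that the freed ynolate is lost as an acetate ester, and the volatile alkyne may be lost on isolation. The fallback carries the C-silyl group through the benzannulation as a traceless substituent at C8 and sets out from 16. Heating 16 with 12 as in step 9 should give 6-{6-[2-(1,3-dioxolan-2-yl)ethyl]-3-hydroxy-2-methoxy-5-[(triisopropylsilyl)oxy]-4-(trimethylsilyl)phenoxy}-7-methoxy-2H-chromen-2-one F6. Methylation as in step 10 would give 6-{6-[2-(1,3-dioxolan-2-yl)ethyl]-2,3-dimethoxy-5-[(triisopropylsilyl)oxy]-4-(trimethylsilyl)phenoxy}-7-methoxy-2H-chromen-2-one F7. TBAF followed by aqueous trifluoroacetic acid should remove the silyl ether, protodesilylate the electron-rich C8 position by ipso protonation and hydrolyse the acetal, coming back to the route at 25.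

**Further compounds**

F1 | step 9 | 2-[2-(1,3-dioxolan-2-yl)ethyl]-4-methoxy-4-(1-methoxyethenyl)-3-[(7-methoxy-2-oxo-2H-chromen-6-yl)oxy]cyclobut-2-en-1-one | COC(=C)C1(OC)C(=O)C(CCC2OCCO2)=C1Oc1cc2ccc(=O)oc2cc1OC
F2 | step 5 | 2-[2-(1,3-dioxolan-2-yl)ethyl]-4-hydroxy-3-methoxycyclobut-2-en-1-one | OC1C(=O)C(CCC2OCCO2)=C1OC
F3 | step 5 | 2-[2-(1,3-dioxolan-2-yl)ethyl]-3,4-dimethoxycyclobut-2-en-1-one | COC1C(=O)C(CCC2OCCO2)=C1OC
F4 | step 5 | sodium 2-[2-(1,3-dioxolan-2-yl)ethyl]-4-methoxy-3-oxocyclobut-1-en-1-olate | [Na+].[O-]C1=C(CCC2OCCO2)C(=O)C1OC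
F5 | step 5 | 3-chloro-2-[2-(1,3-dioxolan-2-yl)ethyl]-4-methoxycyclobut-2-en-1-one | COC1C(=O)C(CCC2OCCO2)=C1Cl
F6 | step 8 | 6-{6-[2-(1,3-dioxolan-2-yl)ethyl]-3-hydroxy-2-methoxy-5-[(triisopropylsilyl)oxy]-4-(trimethylsilyl)phenoxy}-7-methoxy-2H-chromen-2-one | COc1c(O)c([Si](C)(C)C)c(O[Si](C(C)C)(C(C)C)C(C)C)c(CCC2OCCO2)c1Oc1cc2ccc(=O)oc2cc1OC
F7 | step 8 | 6-{6-[2-(1,3-dioxolan-2-yl)ethyl]-2,3-dimethoxy-5-[(triisopropylsilyl)oxy]-4-(trimethylsilyl)phenoxy}-7-methoxy-2H-chromen-2-one | COc1c(OC)c([Si](C)(C)C)c(O[Si](C(C)C)(C(C)C)C(C)C)c(CCC2OCCO2)c1Oc1cc2ccc(=O)oc2cc1OC
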